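**Strategy.** Ring B (C5–C6–C7–C8–C9–C10, eudesmane numbering, with methyl C14 on C10, oxygen on C8 and the C11 unit on C7) is a p-menthan-3-one, and its C7–C8 bond is the one that citronellal closes on the way to isopulegol. The route therefore assembles a ring-A-bearing citronellol analogue (alcohol 6) from (E)-β-ocimene by an enantioselective Diels–Alder reaction. Pyridinium chlorochromate then triggers an oxidation/carbonyl-ene/oxidation cascade that forms C7–C8, the trans-decalin and the C8 ketone in one operation. Conjugation, α-face dihydroxylation of C3=C4, a carbonyl-directed singlet-oxygen ene reaction (C11–OH, C6=C7) and angeloylation complete the target.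

Key step: step 4

**Remarks and assumptions**
- Eudesmane numbering is used for the bicyclic compounds and for the carbons that become them: ring A = C1–C5 and C10, ring B = C5–C10, C11–C13 the three-carbon unit on C7, C14 the methyl on C10, C15 the methyl on C4. β is the face of the C14 methyl, α the opposite face.
- Assumption: the facial sense of the chiral oxazaborolidinium cation in step 2 is taken from the usual pre-transition-state model for α-branched acroleins. The (R)-catalyst is written; its mirror image would be used if the sense proved opposite.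
- The target is (3R,4S,5R,10R): 3α-angeloyloxy, 4α-OH (4β-methyl), 5α-H, 10β-methyl, i.e. a trans-decalin with a cis-3,4-diol monoester.

**Step 1**
Reactants: 1 4-oxobutyl acetate; 2 formaldehyde (37% aqueous)
Product: 3 3-formylbut-3-en-1-yl acetate
Conditions: aq. HCHO, pyrrolidine (10 mol %), propionic acid (10 mol %), i-PrOH, 45 °C
Reagents that add atoms: formaldehyde (compound 2), C=O
Why: Amine-catalysed α-methylenation (Mannich condensation followed by elimination) acts at the only enolisable position of 1, the CH2 next to the formyl group, leaves the acetate untouched and forms no stereocentre.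

**Step 2**
Reactants: 3 3-formylbut-3-en-1-yl acetate; 4 (E)-β-ocimene
Product: 5 2-[(1S,2S)-1-formyl-3-methyl-2-(3-methylbut-2-en-1-yl)cyclohex-3-en-1-yl]ethyl acetate
Conditions: 4 (2 equiv), (R)-B-(o-tolyl)-α,α-diphenylprolinol oxazaborolidine (20 mol %), Tf2NH (18 mol %), CH2Cl2, −78 °C
Reagents that add atoms: none
Why: In this catalytic enantioselective Diels–Alder reaction the 1-alkyl terminus of the s-cis diene of 4 directs the quaternary carbon of 3 to the "ortho" position, the boron-bound formyl group reacts endo and so ends cis to the prenyl arm (trans to the acetoxyethyl arm), and the chiral oxazaborolidinium cation selects the enal face and thereby the absolute configuration of both new stereocentres (later C10 and C5).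

**Step 3**
Reactants: 5 2-[(1S,2S)-1-formyl-3-methyl-2-(3-methylbut-2-en-1-yl)cyclohex-3-en-1-yl]ethyl acetate
Product: 6 2-[(1R,2R)-1,3-dimethyl-2-(3-methylbut-2-en-1-yl)cyclohex-3-en-1-yl]ethan-1-ol
Conditions: N2H4·H2O, KOH, diethylene glycol, 130 °C then 200 °C
Reagents that add atoms: none
Why: Wolff–Kishner reduction in the Huang–Minlon manner should turn the non-enolisable neopentyl aldehyde into the angular methyl C14 while the hot KOH saponifies the acetate, and neither stereocentre can epimerise.

**Step 4**
Reactants: 6 2-[(1R,2R)-1,3-dimethyl-2-(3-methylbut-2-en-1-yl)cyclohex-3-en-1-yl]ethan-1-ol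
Product: 9 eudesma-3,11-dien-8-one (5αH,7αH,10β-methyl), via aldehyde 7 (not isolated), via ene alcohol 8 (not isolated)
Conditions: pyridinium chlorochromate [C5H5NH][CrO3Cl] (3 equiv), CH2Cl2, 25 °C
Reagents that add atoms: none
Why: The chromium reagent first oxidises the primary alcohol of 6 to aldehyde 7, its acidity then activates the formyl group for a type I intramolecular carbonyl-ene (Prins-type) reaction in which C7 of the prenyl group attacks C8 while a C12 hydrogen passes to oxygen, and a second equivalent oxidises the secondary alcohol 8 to ketone 9. The closest known reaction is the pyridinium chlorochromate cyclisation of citronellol to isopulegone, of which 6 is a ring-A-annulated analogue with a rate-enhancing quaternary C10. Ring B closes in the 6-exo-trig mode with respect to both the carbonyl group and the alkene, through a chair transition state built on the trans, pseudo-equatorial C9 and C6 arms, so the trans ring fusion follows from the existing stereocentres C5 and C10. The only new stereocentre that survives the flask, C7, is set by the equatorial isopropenyl group of that chair (also the thermodynamic position after enolisation) and is erased in step 5, while C8 is formed and erased within the cascade. The step needs the aldehyde to choose the prenyl alkene over the ring alkene C3=C4, which is secured because attack at C7 builds a strain-free cyclohexane with a tertiary, cation-like C11 and an allylic hydrogen within reach, whereas attack on C3=C4 would have to build a bridged bicyclo[2.2.2]octane.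

**Step 5**
Reactants: 9 eudesma-3,11-dien-8-one
Product: 10 eudesma-3,7(11)-dien-8-one (5αH,10β-methyl)
Conditions: NaOH, EtOH, 25 °C
Reagents that add atoms: none
Why: Base-mediated isomerisation through the C7 dienolate should move the double bond into conjugation (isopulegone-to-pulegone type), erasing C7 and leaving the non-enolisable C5 and C10 untouched.

**Step 6**
Reactants: 10 eudesma-3,7(11)-dien-8-one
Product: 11 3α,4α-dihydroxyeudesm-7(11)-en-8-one
Conditions: OsO4 (2 mol %), N-methylmorpholine N-oxide, acetone/H2O, 25 °C
Reagents that add atoms: osmium tetroxide, O=[Os](=O)(=O)=O; N-methylmorpholine N-oxide, C[N+]1([O-])CCOCC1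
Why: In this Upjohn dihydroxylation OsO4 should add syn to the electron-rich trisubstituted C3=C4 alkene in preference to the electron-poor tetrasubstituted enone alkene and from the α face, anti to the axial C14 methyl, which sets 3α-OH and 4α-OH (4β-methyl) in one event.

**Step 7**
Reactants: 11 3α,4α-dihydroxyeudesm-7(11)-en-8-one
Product: 13 3α,4α,11-trihydroxyeudesm-6-en-8-one, via hydroperoxide 12 (not isolated)
Conditions: O2, visible light, tetraphenylporphyrin (cat.), CH2Cl2, 0 °C; then PPh3, 0 to 25 °C
Reagents that add atoms: dioxygen, O=O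
Why: In this Schenck ene reaction of an s-cis alkylidene ketone, singlet oxygen should bond to the β carbon C11 and take the axial hydrogen of C6, the alkyl group geminal to the carbonyl (gem selectivity of α,β-unsaturated carbonyl compounds), so that hydroperoxide 12 carries the C6=C7 enone and PPh3 reduces O–OH to OH without touching a stereocentre.

**Step 8**
Reactants: 13 3α,4α,11-trihydroxyeudesm-6-en-8-one; 14 angelic acid
Product: 16 3α-angeloyloxy-4α,11-dihydroxyeudesm-6-en-8-one (target), via mixed anhydride 15 (not isolated)
Conditions: 14, 2,4,6-trichlorobenzoyl chloride, Et3N, toluene, 25 °C; then 13, 80 °C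
Reagents that add atoms: 2,4,6-trichlorobenzoyl chloride, O=C(Cl)c1c(Cl)cc(Cl)cc1Cl (its acyl group is carried only by 15 and is lost again on the way to 16)
Why: Yamaguchi-type esterification through the mixed anhydride without DMAP is the established way to angelates that avoids Z-to-E isomerisation to the tiglate, only the secondary 3α-hydroxyl should react because the C4 and C11 hydroxyls are tertiary, and C3 keeps its configuration since its C–O bond is not touched.

**Compound list**
1 | 4-oxobutyl acetate | CC(=O)OCCCC=O | starting material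
2 | formaldehyde | C=O | starting material
3 | 3-formylbut-3-en-1-yl acetate | CC(=O)OCCC(=C)C=O | intermediate
4 | (E)-β-ocimene, (3E)-3,7-dimethylocta-1,3,6-triene | C=C/C(C)=C/CC=C(C)C | starting material
5 | 2-[(1S,2S)-1-formyl-3-methyl-2-(3-methylbut-2-en-1-yl)cyclohex-3-en-1-yl]ethyl acetate | CC1=CCC[C@](C=O)(CCOC(C)=O)[C@H]1CC=C(C)C | intermediate
6 | 2-[(1R,2R)-1,3-dimethyl-2-(3-methylbut-2-en-1-yl)cyclohex-3-en-1-yl]ethan-1-ol | CC1=CCC[C@](C)(CCO)[C@H]1CC=C(C)C | intermediate
7 | 2-[(1R,2R)-1,3-dimethyl-2-(3-methylbut-2-en-1-yl)cyclohex-3-en-1-yl]acetaldehyde | CC1=CCC[C@](C)(CC=O)[C@H]1CC=C(C)C | intermediate (not isolated)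
8 | eudesma-3,11-dien-8α-ol (5αH,7αH,10β-methyl; hydroxyl and isopropenyl both equatorial) | CC1=CCC[C@]2(C)C[C@H](O)[C@@H](C(C)=C)C[C@H]21 | intermediate (not isolated)
9 | eudesma-3,11-dien-8-one (5αH,7αH,10β-methyl) | CC1=CCC[C@]2(C)CC(=O)[C@@H](C(C)=C)C[C@H]21 | intermediate
10 | eudesma-3,7(11)-dien-8-one (5αH,10β-methyl) | CC1=CCC[C@]2(C)CC(=O)C(=C(C)C)C[C@H]21 | intermediate
11 | 3α,4α-dihydroxyeudesm-7(11)-en-8-one | O[C@@H]1CC[C@]2(C)CC(=O)C(=C(C)C)C[C@H]2[C@]1(C)O | intermediate
12 | 11-hydroperoxy-3α,4α-dihydroxyeudesm-6-en-8-one | O[C@@H]1CC[C@]2(C)CC(=O)C(C(C)(C)OO)=C[C@H]2[C@]1(C)O | intermediate (not isolated)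
13 | 3α,4α,11-trihydroxyeudesm-6-en-8-one | O[C@@H]1CC[C@]2(C)CC(=O)C(C(C)(C)O)=C[C@H]2[C@]1(C)O | intermediate
14 | angelic acid, (Z)-2-methylbut-2-enoic acid | C/C=C(/C)C(=O)O | starting material
15 | angelic 2,4,6-trichlorobenzoic anhydride | C/C=C(/C)C(=O)OC(=O)c1c(Cl)cc(Cl)cc1Cl | intermediate (not isolated)
16 | (3R,4S,5R,10R)-3α-angeloyloxy-4α,11-dihydroxyeudesm-6-en-8-one | C/C=C(/C)C(=O)O[C@@H]1CC[C@]2(C)CC(=O)C(C(C)(C)O)=C[C@H]2[C@]1(C)O | target

**Total step count:** 8
**Longest linear sequence:** 8 steps (1 → 3 → 5 → 6 → 9 → 10 → 11 → 13 → 16)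

**Steps most likely to fail**

Step 2. The cycloaddition may suffer from catalyst binding at the acetate carbonyl, from poor endo orientation, or from poor facial discrimination with an α-branched acrolein.

Step 4. The chromium cascade may stall at aldehyde 7, over-oxidise, or let the formyl group react with the ring alkene. The fallback closes ring B at the acyl oxidation level; it sets out from 6 and comes back at 10, replacing steps 4 and 5. TEMPO (cat.) with PhI(OAc)2 in MeCN/H2O gives 2-[(1R,2R)-1,3-dimethyl-2-(3-methylbut-2-en-1-yl)cyclohex-3-en-1-yl]acetic acid F1. (COCl)2 with catalytic DMF gives 2-[(1R,2R)-1,3-dimethyl-2-(3-methylbut-2-en-1-yl)cyclohex-3-en-1-yl]acetyl chloride F2. SnCl4 (CH2Cl2, −78 °C) then promotes an intramolecular aliphatic Friedel–Crafts acylation: C7 attacks the acylium ion and chloride traps the C11 cation, giving 11-chloroeudesm-3-en-8-one F3. Et3N eliminates HCl across C7–C11 and delivers the conjugated enone 10 directly.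

Step 7. The photooxygenation may be too slow on the twisted enone, or hydrogen abstraction may occur from a C11 methyl group instead of C6. The fallback introduces the C11 oxygen and the C6=C7 bond separately and moves the dihydroxylation to the end; it sets out from 10 and comes back at 13. H2O2/NaOH (MeOH, 0 °C), a nucleophilic epoxidation that ignores the isolated C3=C4 alkene, gives 7,11-epoxyeudesm-3-en-8-one F4. SmI2 (THF/MeOH, −78 °C) cleaves the C7–O bond reductively to 11-hydroxyeudesm-3-en-8-one F5. IBX (DMSO, 65 °C) dehydrogenates the ketone, necessarily towards C6 because C10 is quaternary, to 11-hydroxyeudesma-3,6-dien-8-one F6. OsO4 with N-methylmorpholine N-oxide then dihydroxylates C3=C4 from the α face as in step 6 and gives 13.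

**Further compounds**
F1 | step 4 | 2-[(1R,2R)-1,3-dimethyl-2-(3-methylbut-2-en-1-yl)cyclohex-3-en-1-yl]acetic acid | CC1=CCC[C@](C)(CC(=O)O)[C@H]1CC=C(C)C
F2 | step 4 | 2-[(1R,2R)-1,3-dimethyl-2-(3-methylbut-2-en-1-yl)cyclohex-3-en-1-yl]acetyl chloride | CC1=CCC[C@](C)(CC(=O)Cl)[C@H]1CC=C(C)C
F3 | step 4 | 11-chloroeudesm-3-en-8-one (5αH,10β-methyl; C7 epimers) | CC1=CCC[C@]2(C)CC(=O)C(C(C)(C)Cl)C[C@H]21
F4 | step 7 | 7,11-epoxyeudesm-3-en-8-one (5αH,10β-methyl; C7 epimers) | CC1=CCC[C@]2(C)CC(=O)C3(OC3(C)C)C[C@H]21
F5 | step 7 | 11-hydroxyeudesm-3-en-8-one (5αH,7αH,10β-methyl) | CC1=CCC[C@]2(C)CC(=O)[C@@H](C(C)(C)O)C[C@H]21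
F6 | step 7 | 11-hydroxyeudesma-3,6-dien-8-one (5αH,10β-methyl) | CC1=CCC[C@]2(C)CC(=O)C(C(C)(C)O)=C[C@H]21
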